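## Structural features

The target is an eremophilane ester built on a cis-fused decalin. Ring A (C1–C5 and C10) carries the C3 acyloxy group and the C4 methyl; ring B (C5–C10) carries the C7 isopropenyl group, the C8 ketone and the C9 hydroxyl; C5 is the quaternary angular carbon, and C3 is esterified by (2E,4R)-4-angeloyloxyhex-2-enoic acid. Five stereocentres are contiguous (C3–C4–C5–C10–C9), C7 is the sixth on the bicycle and C4' of the side chain the seventh. The C4 methyl, C5 methyl, C10 hydrogen, C7 isopropenyl and C9 hydroxyl all lie on the β face and the C3 oxygen on the α face. In the chair–chair conformer that has C4 axial on ring B, every substituent except the angular methyl is equatorial, so C3, C4, C7 and C9 all hold their thermodynamically preferred configurations. The fragile groups are the C7 isopropenyl group β,γ to the C8 ketone (base or strong acid would conjugate it to the isopropylidene ketone), the α-ketol at C8/C9, the (Z)-angelate (isomerises to the tiglate) and the γ-acyloxy enoate. The real difficulty is twofold: the vicinal C4/C5 centres with cis methyls at a cis ring fusion, and the C8-ketone/C9-hydroxyl pattern next to the ring fusion, whose C9 oxygen must end on the convex face. The key step exploits ring B: with the C5 methyl and C7 isopropenyl 1,3-cis it is a meta-menthane, the skeleton released by opening the cyclopropane of 3-carene. The resulting enone already has the angular methyl on its β-carbon (C5), so ring A can be annulated across C5 and C10.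

## Logic of the disconnections

25 ⇒ 24 ⇒ 23 ⇒ 22: the C9 O–Si bond, the C8 carbonyl and the C8 O–Si bond are taken back in that order. The C8 ketone makes C7 and C9 enolisable and the isopropenyl group prone to conjugation, so it should appear only after the last basic or reducing operation. This leaves two differentiated silyl ethers and demands a selective cleavage of the smaller silyl group and non-basic final conditions.

22 ⇒ 14 + 20: the C3 O–acyl bond is cut. This separates the whole side chain as a preformed acid and leaves one free secondary alcohol on the bicycle. The forward esterification must not isomerise the angelate or the enoate.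

20 ⇒ 18 + 19 and 18 ⇒ 15 + 16: the C2'=C3' alkene is cut by cross-metathesis logic and the angelate C–O acyl bond by acylation logic. The side chain then comes from three small commercial pieces with the carbinol stereocentre bought in. The forward steps demand E-selective metathesis that ignores the trisubstituted angelate alkene and an acylation that keeps the Z geometry.

14 ⇒ 13 ⇒ 12: the C3 carbinol C–H bond is removed (ketone), then the C3 ketone is returned to its enol silane. The equatorial C3 alcohol and the equatorial C4 methyl are both thermodynamic, so reduction and α-epimerisation can be run under equilibrium control while no ring-B ketone is present. The demand is a reduction that gives the more stable alcohol despite the axial angular methyl.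

12 ⇒ 11 ⇒ 10 ⇒ 9 ⇒ 7: the C9 O–Si bond, the C9 carbinol C–H bond, the C8 O–Si bond and the C8–O bond are removed in turn. This is a 1,2-carbonyl transposition written backwards: the C8 oxygen comes from the kinetic enolate of the C9 ketone and the C9 ketone is then reduced. The ring-A enol silane keeps C3 masked throughout. The demand is hydride delivery to the concave α face of C9. An oxygen substituent carried on C8 of the enone before the annulation was considered and rejected, because it would not remove this demand and would crowd the key step.

7 ⇒ 3 + 5 (through 6): C4–C5 and C1–C10 are cut, which removes ring A and three stereocentres (C4, C5, C10) at once. What remains is a monocyclic enone with one stereocentre and an achiral diene. The forward step must form a bond to a fully substituted β-carbon, anti to the C7 substituent, and close the ring cis.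

3 ⇒ 2 ⇒ 1 and 5 ⇒ 4: the cyclopropane C–C bond next to the carbonyl is re-formed and the ketone oxygen removed, leading to the chiral-pool hydrocarbon whose C1 becomes C7 of the target (the S enone maps onto the required C7 configuration). The diene is the enol silane of a vinyl ketone. The demand is kinetic loss of a methyl proton after ring opening, so that the isopropenyl group and the stereocentre survive.

## Other disconnections considered

Alternative 1: The cut is C1–C10, made with a temporary C3–C8 bond that exists only in the precursor. The product of the key step would be A1, the cis-fused 4β,5β-dimethyl decalin with a C3 ketone and a C8=C9 alkene. It would arise by anionic oxy-Cope rearrangement of the bicyclo[2.2.2]octenol A2, itself reached by phenol dearomatisation, Diels–Alder reaction and vinyl addition.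
- In its favour: the rigid bicycle transfers its geometry completely, so the cis fusion and the C4/C5 relationship are fixed by the substrate and not by an open transition state. On this point it is the better plan. The C8=C9 alkene is also a more direct handle for the C8/C9 oxygens than a C9 ketone that has to be transposed, which is a second point where it is better.
- Against it here: A1 lacks the C7 isopropenyl group and its stereocentre, and introducing it next to a C8 carbonyl tends to give the conjugated isopropylidene isomer. The dearomatisation route is racemic unless an auxiliary is added. The vinyl group and the C4 methyl must both sit syn to the etheno bridge.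
- Comparison: mechanistically both plans are reliable pericyclic or stepwise polar processes. On step economy the chosen plan reaches its annulated intermediate in four steps with C7 already set, whereas this one needs more steps before the key step and more after it for C7.

Alternative 2: The cut is C5–C10. The product of the key step would be the cyclohexene acid A3, formed by Ireland–Claisen ring contraction of the silyl ketene acetal of the alkenyl δ-lactone A4. The allylic C3–O bond breaks, C5–C10 forms and C9 emerges as the carboxyl carbon.
- In its favour: C5 and C10 are set by chirality transfer from one carbinol centre and one alkene geometry. The C3=C4 alkene left in A3 would allow hydroboration to install the C3 oxygen and the C4 hydrogen in one stereospecific step, which is at least the equal of the equilibrium-controlled ring-A sequence chosen here.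
- Against it here: A4 needs a stereodefined tetrasubstituted alkene, and the δ-lactone must rearrange through a strained bicyclic boat. Ring B is not formed at all; it must be closed later between C9 and C8, and C7 with its isopropenyl group is not addressed.
- Comparison: structurally it solves the quaternary centre well but leaves ring B and its three functionalised carbons open, so the chosen plan is clearly shorter. Mechanistically the sigmatropic step is more predictable at C5/C10 than the Mukaiyama–Michael step is at C4.

Alternative 3: The cuts are C5–C6 and C7–C8. The product of the key step would be A5, formed by Diels–Alder addition of the ring-A ethoxydiene A6 (diene unit C5=C10–C9=C8) to the dienophile A7 (but-3-en-2-one).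
- In its favour: C3 and C4 are set on a simple cyclohexane before annulation, oxygen is delivered directly to C8, and the acetyl group at C7 is a two-carbon precursor of the isopropenyl group. Avoiding any carbonyl transposition is a point where it is the better plan.
- Against it here: the C5 terminus of A6 carries its methyl in the inside (cis) position, which disfavours the s-cis conformer and makes the quaternary-centre-forming cycloaddition slow. The C9=C10 alkene of A5 must then be turned into a C9 hydroxyl and a C10 hydrogen on the face of the angular methyl; additions anti to that methyl would give the trans fusion. The acetyl group must be methylenated next to an epimerisable centre.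
- Comparison: step counts are similar. The chosen plan secures the cis fusion by the annulation itself and takes C7 from the chiral pool. This alternative is the equal of the chosen plan for C3/C4 control and better at C8, but weaker at C5 and C10.

Key step: step 4

Convention: eremophilane numbering is used for all bicyclic compounds (ring A = C1–C5 and C10, ring B = C5–C10); β is the face of the C5 methyl group and α the opposite face.

Assumption: (R)-pent-1-en-3-ol is bought as the single enantiomer; angelic acid, acrylic acid, pent-1-en-3-one and (+)-3-carene are commercial.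

## Route

Step 1
Reactants: 1 (+)-3-carene
Product: 2 car-3-en-5-one, (1R,6S)-4,7,7-trimethylbicyclo[4.1.0]hept-3-en-2-one
Conditions: CrO3, 3,5-dimethylpyrazole, CH2Cl2, −20 °C
Reagents that add atoms: chromium trioxide, O=[Cr](=O)=O
Why: Allylic oxidation with the CrO3–3,5-dimethylpyrazole complex attacks the methylene flanked by the alkene CH and the cyclopropane, giving the β-methyl enone conjugated to the three-membered ring; neither stereocentre is touched.

Step 2
Reactants: 2 car-3-en-5-one
Product: 3 (S)-3-methyl-5-(prop-1-en-2-yl)cyclohex-2-en-1-one
Conditions: TsOH·H2O (10 mol %), PhMe, 60 °C, stopped at full conversion of 2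
Reagents that add atoms: none
Why: Acid-catalysed cyclopropyl ketone cleavage (cyclopropylcarbinyl to homoallyl cation): the external bond between the α-carbon and the gem-dimethyl carbon breaks to a tertiary cation and a dienol, and E1 loss of one of six methyl protons gives the isopropenyl group; the stereocentre (carene C1, future C7) is not involved and keeps its configuration.

Step 3
Reactants: 4 pent-1-en-3-one
Product: 5 tert-butyldimethyl[(3Z)-penta-1,3-dien-3-yloxy]silane
Conditions: TBSOTf, Et3N, Et2O, 0 °C
Reagents that add atoms: tert-butyldimethylsilyl triflate, CC(C)(C)[Si](C)(C)OS(=O)(=O)C(F)(F)F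
Why: Soft enolisation and O-silylation of the ethyl ketone gives the 2-silyloxydiene; the Z enol geometry (methyl cis to oxygen) is the usual outcome for ethyl ketones under amine/silyl triflate conditions.

Step 4
Reactants: 3 (S)-3-methyl-5-(prop-1-en-2-yl)cyclohex-2-en-1-one; 5 tert-butyldimethyl[(3Z)-penta-1,3-dien-3-yloxy]silane
Product: 7 3-(tert-butyldimethylsilyloxy)-4β,5β-dimethyl-7β-(prop-1-en-2-yl)-10βH-cis-decal-2-en-9-one, via Mukaiyama–Michael adduct 6 (not isolated)
Conditions: 5 (1.5 equiv) and HNTf2 (5 mol %) premixed, CH2Cl2, −78 °C; then 3, −78 → −40 °C; Et3N quench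
Reagents that add atoms: none
Why: HNTf2 is consumed at once by a little of 5 to give TBSNTf2, the true catalyst, so the isopropenyl group of 3 never meets free strong acid; this premixing is the one design change made to the precursor pair. The silyl Lewis acid activates the enone, and the silyl enol carbon C4 of 5 adds to the fully substituted C5 (Mukaiyama–Michael), giving the C9 enol silane 6 with a tethered vinyl ketone. C10 of that enol silane then adds to C1 in a 6-(enolexo)-endo-trig Michael closure of ring A, the silyl group ending on the C3 oxygen as the Δ2 enol silane and TBSNTf2 being released. The closest known reaction type is the triflimide-catalysed double Michael annulation of 2-silyloxydienes with hindered β,β-disubstituted cyclohexenones, which takes the place of a Diels–Alder reaction that such enones resist. C5 is controlled by C7: the nucleophile enters axially on the half-chair with the isopropenyl group pseudo-equatorial, trans to it (the trans-3,5 preference of 5-substituted cyclohexenones). C10 is controlled by the tether: the chain sits axial on the α face and can only reach the α face of C10, so the fusion must be cis. C4 depends on the Z enol geometry and an open transition state and is the least secure centre, but it becomes epimerisable and converges in step 9. The regioselectivity needed (reaction at the enol carbon and not the vinyl terminus of 5) is inherent to silyl enol ethers.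

Step 5
Reactants: 7 3-(tert-butyldimethylsilyloxy)-4β,5β-dimethyl-7β-(prop-1-en-2-yl)-10βH-cis-decal-2-en-9-one
Product: 9 8β-hydroxy derivative of 7 (8β-hydroxy-9-ketone), via potassium enolate 8 (not isolated)
Conditions: KN(SiMe3)2, THF, −78 °C; 3-phenyl-2-(phenylsulfonyl)oxaziridine, −78 °C; aq. NH4Cl
Reagents that add atoms: 3-phenyl-2-(phenylsulfonyl)oxaziridine, O=S(=O)(c1ccccc1)N1OC1c1ccccc1
Why: Kinetic deprotonation takes the C8 methylene and not the C10 methine, and Davis enolate hydroxylation should put oxygen on the convex β face along the axial trajectory, because the concave α face is screened by the C4–H that points under ring B; the enol silane of ring A is inert to base and to the oxaziridine at −78 °C.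

Step 6
Reactants: 9 8β-hydroxy-9-ketone
Product: 10 8β-(triethylsilyloxy)-9-ketone
Conditions: Et3SiCl, imidazole, DMF, 0 → 25 °C
Reagents that add atoms: chlorotriethylsilane, CC[Si](Cl)(CC)CC
Why: Silylation of the secondary ketol hydroxyl under mild base blocks the acyloin shift and hydroxyl-directed hydride delivery, and places a bulky axial group on the β face next to the carbonyl.

Step 7
Reactants: 10 8β-(triethylsilyloxy)-9-ketone
Product: 11 9β-alcohol (8β-triethylsilyloxy-9β-hydroxy)
Conditions: LiAlH4, Et2O, −78 °C; Rochelle salt work-up
Reagents that add atoms: none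
Why: Hydride reduction under polar Felkin–Anh control: the small hydride should add anti to the axial C8–O bond, from the α face, because the axial silyloxy group blocks the equatorial β trajectory, giving the equatorial 9β-alcohol; the ring-A enol silane and the silyl ether do not react with LiAlH4 at −78 °C.

Step 8
Reactants: 11 9β-alcohol
Product: 12 9β-(tert-butyldimethylsilyloxy)-8β-(triethylsilyloxy) bis-silyl ether
Conditions: TBSOTf, 2,6-lutidine, CH2Cl2, −78 → 0 °C
Reagents that add atoms: tert-butyldimethylsilyl triflate, CC(C)(C)[Si](C)(C)OS(=O)(=O)C(F)(F)F
Why: Silyl triflate silylation of a hindered secondary alcohol; the C9 oxygen now carries the more robust silyl group, so that the C8 oxygen can be freed first later.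

Step 9
Reactants: 12 bis-silyl ether with ring-A enol silane
Product: 13 C3 ketone (4β-methyl, equatorial)
Conditions: K2CO3, MeOH, 25–40 °C
Reagents that add atoms: none
Why: Methanolysis of the silyl enol ether (an enolate is a leaving group comparable to a phenoxide) releases the C3 ketone while the two alkyl silyl ethers stay; the same medium equilibrates C4 through the enolate to the equatorial 4β-methyl epimer, since an axial 4α-methyl would be 1,3-diaxial to the C10–C9 bond. No ring-B ketone is present, so the isopropenyl group and C10 are not at risk.

Step 10
Reactants: 13 C3 ketone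
Product: 14 3α-alcohol (equatorial)
Conditions: Li, NH3(l), THF, t-BuOH, −78 °C; NH4Cl
Reagents that add atoms: none
Why: Dissolving-metal reduction gives the thermodynamically more stable equatorial alcohol, whereas hydride reagents would be steered by the syn-axial C5 methyl to the axial epimer; isolated alkenes and alkyl silyl ethers are inert, and no α-oxygenated ketone is present.

Step 11
Reactants: 15 (R)-pent-1-en-3-ol; 16 angelic acid
Product: 18 (R)-pent-1-en-3-yl (Z)-2-methylbut-2-enoate, via mixed anhydride 17 (not isolated)
Conditions: 16, 2,4,6-trichlorobenzoyl chloride, Et3N, PhMe, 25 °C; then 15, 80 °C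
Reagents that add atoms: none
Why: Yamaguchi mixed-anhydride acylation run without a nucleophilic pyridine catalyst, the protocol chosen for angelates because it avoids Z-to-E isomerisation; the carbinol C–O bond is not broken, so the R centre is kept.

Step 12
Reactants: 18 (R)-pent-1-en-3-yl (Z)-2-methylbut-2-enoate; 19 acrylic acid
Product: 20 (2E,4R)-4-{[(2Z)-2-methylbut-2-enoyl]oxy}hex-2-enoic acid
Conditions: second-generation Hoveyda–Grubbs catalyst (5 mol %), 19 (4 equiv), CH2Cl2, 40 °C
Reagents that add atoms: none
Why: Olefin cross-metathesis between a monosubstituted allylic ester and an acrylate partner is E-selective; the trisubstituted, electron-poor angelate alkene does not engage the ruthenium carbene.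

Step 13
Reactants: 14 3α-alcohol; 20 (2E,4R)-4-{[(2Z)-2-methylbut-2-enoyl]oxy}hex-2-enoic acid
Product: 22 C3 ester with 8β-triethylsilyloxy and 9β-tert-butyldimethylsilyloxy groups, via mixed anhydride 21 (not isolated)
Conditions: 20, 2,4,6-trichlorobenzoyl chloride, Et3N, PhMe, 25 °C; then 14, DMAP, 25 °C
Reagents that add atoms: none
Why: Yamaguchi esterification of the only free hydroxyl, an equatorial secondary alcohol; acylation with retention at C3, at ambient temperature to spare the angelate and enoate geometries.

Step 14
Reactants: 22 bis-silyl ester
Product: 23 8β-alcohol (9β-tert-butyldimethylsilyloxy retained)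
Conditions: HF·pyridine, pyridine, THF, 0 °C
Reagents that add atoms: none
Why: Buffered fluoride cleaves the triethylsilyl ether selectively in the presence of the hindered tert-butyldimethylsilyl ether; the esters are stable to these weakly acidic conditions.

Step 15
Reactants: 23 8β-alcohol
Product: 24 C8 ketone with 9β-(tert-butyldimethylsilyloxy)
Conditions: Dess–Martin periodinane, NaHCO3, CH2Cl2, 0 → 25 °C
Reagents that add atoms: none
Why: Dess–Martin oxidation of a hindered axial secondary alcohol under buffered, non-enolising conditions; the C8 stereocentre is erased, and C7 and C9 already hold their equatorial, thermodynamically preferred configurations.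

Step 16
Reactants: 24 C8 ketone with 9β-(tert-butyldimethylsilyloxy)
Product: 25 (1R,2R,4aS,5R,7R,8aR)-5-hydroxy-1,8a-dimethyl-6-oxo-7-(prop-1-en-2-yl)decahydronaphthalen-2-yl (2E,4R)-4-{[(2Z)-2-methylbut-2-enoyl]oxy}hex-2-enoate
Conditions: HF·pyridine, THF, 0 → 25 °C
Reagents that add atoms: none
Why: Fluoride desilylation under mildly acidic conditions frees the C9 hydroxyl without the base that would conjugate the isopropenyl group, shift the ketol or isomerise the angelate.

## Compound list

1 | (+)-3-carene, (1S,6R)-3,7,7-trimethylbicyclo[4.1.0]hept-3-ene | CC1=CC[C@@H]2[C@H](C1)C2(C)C | starting material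
2 | car-3-en-5-one, (1R,6S)-4,7,7-trimethylbicyclo[4.1.0]hept-3-en-2-one | CC1=CC(=O)[C@@H]2[C@H](C1)C2(C)C | intermediate
3 | (S)-3-methyl-5-(prop-1-en-2-yl)cyclohex-2-en-1-one | C=C(C)[C@H]1CC(C)=CC(=O)C1 | intermediate
4 | pent-1-en-3-one | CCC(=O)C=C | starting material
5 | tert-butyldimethyl[(3Z)-penta-1,3-dien-3-yloxy]silane | C=C/C(O[Si](C)(C)C(C)(C)C)=C/C | intermediate
6 | Mukaiyama–Michael adduct: C9 tert-butyldimethylsilyl enol ether (C9=C10) of the ring-B ketone, C5 bearing the β-methyl and on the α face the C4 chain CH(CH3)C(=O)CH=CH2 (C4 as in 7) | C=C(C)[C@H]1C[C@](C)([C@@H](C)C(=O)C=C)C=C(O[Si](C)(C)C(C)(C)C)C1 | intermediate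
7 | 3-(tert-butyldimethylsilyloxy)-4β,5β-dimethyl-7β-(prop-1-en-2-yl)-10βH-cis-decal-2-en-9-one | C=C(C)[C@H]1C[C@@]2(C)[C@H](CC=C(O[Si](C)(C)C(C)(C)C)[C@@H]2C)C(=O)C1 | intermediate
8 | potassium Δ8(9)-enolate of 7 | C=C(C)[C@H]1C[C@@]2(C)[C@H](CC=C(O[Si](C)(C)C(C)(C)C)[C@@H]2C)C([O-])=C1.[K+] | intermediate
9 | 8β-hydroxy-3-(tert-butyldimethylsilyloxy)-4β,5β-dimethyl-7β-(prop-1-en-2-yl)-10βH-cis-decal-2-en-9-one | C=C(C)[C@H]1C[C@@]2(C)[C@H](CC=C(O[Si](C)(C)C(C)(C)C)[C@@H]2C)C(=O)[C@H]1O | intermediate
10 | 8β-(triethylsilyloxy) ether of 9 | C=C(C)[C@H]1C[C@@]2(C)[C@H](CC=C(O[Si](C)(C)C(C)(C)C)[C@@H]2C)C(=O)[C@H]1O[Si](CC)(CC)CC | intermediate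
11 | 9β-hydroxy-8β-(triethylsilyloxy)-3-(tert-butyldimethylsilyloxy)-4β,5β-dimethyl-7β-(prop-1-en-2-yl)-10βH-cis-decal-2-ene | C=C(C)[C@H]1C[C@@]2(C)[C@H](CC=C(O[Si](C)(C)C(C)(C)C)[C@@H]2C)[C@@H](O)[C@H]1O[Si](CC)(CC)CC | intermediate
12 | 9β-(tert-butyldimethylsilyloxy) ether of 11 | C=C(C)[C@H]1C[C@@]2(C)[C@H](CC=C(O[Si](C)(C)C(C)(C)C)[C@@H]2C)[C@@H](O[Si](C)(C)C(C)(C)C)[C@H]1O[Si](CC)(CC)CC | intermediate
13 | 9β-(tert-butyldimethylsilyloxy)-8β-(triethylsilyloxy)-4β,5β-dimethyl-7β-(prop-1-en-2-yl)-10βH-cis-decalin-3-one | C=C(C)[C@H]1C[C@@]2(C)[C@H](CCC(=O)[C@@H]2C)[C@@H](O[Si](C)(C)C(C)(C)C)[C@H]1O[Si](CC)(CC)CC | intermediate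
14 | 3α-alcohol of 13 (9β-tert-butyldimethylsilyloxy, 8β-triethylsilyloxy, 4β,5β-dimethyl, 7β-isopropenyl, 10βH) | C=C(C)[C@H]1C[C@@]2(C)[C@H](CC[C@@H](O)[C@@H]2C)[C@@H](O[Si](C)(C)C(C)(C)C)[C@H]1O[Si](CC)(CC)CC | intermediate
15 | (R)-pent-1-en-3-ol | C=C[C@@H](CC)O | starting material
16 | angelic acid, (Z)-2-methylbut-2-enoic acid | C/C=C(/C)C(=O)O | starting material
17 | (Z)-2-methylbut-2-enoic 2,4,6-trichlorobenzoic anhydride | C/C=C(/C)C(=O)OC(=O)c1c(Cl)cc(Cl)cc1Cl | intermediate
18 | (R)-pent-1-en-3-yl (Z)-2-methylbut-2-enoate | C=C[C@@H](CC)OC(=O)/C(C)=C\C | intermediate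
19 | acrylic acid | C=CC(=O)O | starting material
20 | (2E,4R)-4-{[(2Z)-2-methylbut-2-enoyl]oxy}hex-2-enoic acid | OC(=O)/C=C/[C@@H](CC)OC(=O)/C(C)=C\C | intermediate
21 | mixed anhydride of 20 with 2,4,6-trichlorobenzoic acid | O=C(OC(=O)/C=C/[C@@H](CC)OC(=O)/C(C)=C\C)c1c(Cl)cc(Cl)cc1Cl | intermediate
22 | 3α-[(2E,4R)-4-angeloyloxyhex-2-enoyloxy]-9β-(tert-butyldimethylsilyloxy)-8β-(triethylsilyloxy)-4β,5β-dimethyl-7β-(prop-1-en-2-yl)-10βH-cis-decalin | C=C(C)[C@H]1C[C@@]2(C)[C@H](CC[C@@H](OC(=O)/C=C/[C@@H](CC)OC(=O)/C(C)=C\C)[C@@H]2C)[C@@H](O[Si](C)(C)C(C)(C)C)[C@H]1O[Si](CC)(CC)CC | intermediate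
23 | 8β-alcohol from 22 (9β-tert-butyldimethylsilyloxy retained) | C=C(C)[C@H]1C[C@@]2(C)[C@H](CC[C@@H](OC(=O)/C=C/[C@@H](CC)OC(=O)/C(C)=C\C)[C@@H]2C)[C@@H](O[Si](C)(C)C(C)(C)C)[C@H]1O | intermediate
24 | 9β-(tert-butyldimethylsilyl) ether of the target (C8 ketone) | C=C(C)[C@H]1C[C@@]2(C)[C@H](CC[C@@H](OC(=O)/C=C/[C@@H](CC)OC(=O)/C(C)=C\C)[C@@H]2C)[C@@H](O[Si](C)(C)C(C)(C)C)C1=O | intermediate
25 | (1R,2R,4aS,5R,7R,8aR)-5-hydroxy-1,8a-dimethyl-6-oxo-7-(prop-1-en-2-yl)decahydronaphthalen-2-yl (2E,4R)-4-{[(2Z)-2-methylbut-2-enoyl]oxy}hex-2-enoate | C=C(C)[C@H]1C[C@@]2(C)[C@H](CC[C@@H](OC(=O)/C=C/[C@@H](CC)OC(=O)/C(C)=C\C)[C@@H]2C)[C@@H](O)C1=O | target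

## Step count and least certain steps

Total step count: 16. Longest linear sequence: 13 steps (steps 1, 2, 4–10, 13–16 from compound 1); steps 3, 11 and 12 are side branches.

**Step 4 (key step).** The intermolecular addition to the fully substituted C5 may be slow, so that acid-induced protodesilylation or polymerisation of the diene, or protonation of the isopropenyl group, outruns it; facial selectivity at C5 could also be incomplete. Fallback: set out from 3 and separate the two bond formations, so that the hindered bond is made with a robust nucleophile and the vinyl ketone is created afterwards. Triflimide-catalysed Mukaiyama–Michael addition of (Z)-tert-butyldimethyl(pent-2-en-3-yloxy)silane F1 (from pentan-3-one, TBSOTf, Et3N) to 3 would give the C9 enol silane with an ethyl ketone side chain F2. Kinetic enolisation of the ethyl ketone (LiN(iPr)2, −78 °C) and selenenylation with one equivalent of PhSeBr would give the α-phenylselanyl ketone F3, and oxidation with H2O2/pyridine with syn-elimination would give 6. Ring closure of 6 with catalytic HNTf2 returns to the route at 7.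

**Step 2.** After ring opening the cation may lose the ring methine proton, or the isopropenyl group may be re-protonated; either path leads to the isopropylidene isomer and on to aromatisation. Base-mediated elimination of a tertiary halide is not an option because it would re-close the cyclopropane. Fallback: set out from 2 and trap the cation with water (dilute H2SO4, THF/H2O) as (S)-5-(2-hydroxypropan-2-yl)-3-methylcyclohex-2-en-1-one F4, then dehydrate by syn-elimination with the Burgess reagent (PhMe, 50 °C), which favours the methyl hydrogens, returning at 3.

**Step 7 (with the face selectivity of step 5).** Hydride may enter from the convex β face instead, giving the axial 9α-alcohol. This becomes likely if the oxaziridine in step 5 had attacked trans to the isopropenyl group, which would leave the silyloxy group equatorial and remove the bias. Fallback: set out from 10 and put C9 under thermodynamic control by Meerwein–Ponndorf–Verley reduction with equilibration (Al(OiPr)3, i-PrOH, a little acetone, PhMe, 80 °C). The equatorial 9β-alcohol is strongly preferred because an axial C9 oxygen is 1,3-diaxial to C4. This returns at 11 and makes no new compound (F0).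

**Step 10.** Protonation under incomplete equilibrium control may leave some axial 3β-alcohol, and prolonged exposure may erode the silyl ethers. Fallback: set out from 13 and reduce kinetically with LiBH(s-Bu)3 (THF, −78 °C), which attacks anti to the axial C5 methyl to give the axial 3β-alcohol F5. Mitsunobu esterification of F5 with 20 (PPh3, diisopropyl azodicarboxylate, PhMe, 0 °C) inverts C3 and returns to the route at 22.

**Step 12.** Productive metathesis of the α-branched allylic ester may be slow, with self-metathesis of the acrylate partner or ruthenium hydride double-bond migration competing. Fallback: set out from 16 and build the enoate by olefination instead.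
- L-Proline-catalysed α-aminoxylation of butanal with nitrosobenzene would give (R)-2-[(phenylamino)oxy]butanal F6.
- Horner–Wadsworth–Emmons reaction in the same flask with tert-butyl diethylphosphonoacetate (LiCl, i-Pr2NEt) would give tert-butyl (2E,4R)-4-[(phenylamino)oxy]hex-2-enoate F7.
- N–O cleavage (Zn, AcOH) would give tert-butyl (2E,4R)-4-hydroxyhex-2-enoate F8.
- Acylation with 16 through anhydride 17, as in step 11, would give tert-butyl (2E,4R)-4-{[(2Z)-2-methylbut-2-enoyl]oxy}hex-2-enoate F9.
- Cleavage of the tert-butyl ester (CF3CO2H, CH2Cl2, 0 °C) returns at 20.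

## Further compounds

F1 | step 4 | (Z)-tert-butyldimethyl(pent-2-en-3-yloxy)silane | C/C=C(/CC)O[Si](C)(C)C(C)(C)C
F2 | step 4 | C9 tert-butyldimethylsilyl enol ether (C9=C10) bearing at C5 the β-methyl and the α-oriented C4 chain CH(CH3)C(=O)CH2CH3 | C=C(C)[C@H]1C[C@](C)([C@@H](C)C(=O)CC)C=C(O[Si](C)(C)C(C)(C)C)C1
F3 | step 4 | α-phenylselanyl ketone from F2 (selenide carbon unassigned) | C=C(C)[C@H]1C[C@](C)([C@@H](C)C(=O)C(C)[Se]c2ccccc2)C=C(O[Si](C)(C)C(C)(C)C)C1
F4 | step 2 | (S)-5-(2-hydroxypropan-2-yl)-3-methylcyclohex-2-en-1-one | CC(C)(O)[C@H]1CC(C)=CC(=O)C1
F0 | step 7 | none | none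
F5 | step 10 | 3β-alcohol, C3 epimer of 14 | C=C(C)[C@H]1C[C@@]2(C)[C@H](CC[C@H](O)[C@@H]2C)[C@@H](O[Si](C)(C)C(C)(C)C)[C@H]1O[Si](CC)(CC)CC
F6 | step 12 | (R)-2-[(phenylamino)oxy]butanal | O=C[C@@H](CC)ONc1ccccc1
F7 | step 12 | tert-butyl (2E,4R)-4-[(phenylamino)oxy]hex-2-enoate | CC(C)(C)OC(=O)/C=C/[C@@H](CC)ONc1ccccc1
F8 | step 12 | tert-butyl (2E,4R)-4-hydroxyhex-2-enoate | CC(C)(C)OC(=O)/C=C/[C@@H](CC)O
F9 | step 12 | tert-butyl (2E,4R)-4-{[(2Z)-2-methylbut-2-enoyl]oxy}hex-2-enoate | CC(C)(C)OC(=O)/C=C/[C@@H](CC)OC(=O)/C(C)=C\C
A1 | alternative 1 | cis-fused 1,8a-dimethyl-3,4,4a,7,8,8a-hexahydronaphthalen-2(1H)-one (C3 ketone, C8=C9 alkene, 4β,5β-dimethyl, 10βH) | C1C[C@@]2(C)[C@H](CCC(=O)[C@@H]2C)C=C1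
A2 | alternative 1 | 3,4-dimethyl-2-vinylbicyclo[2.2.2]oct-5-en-2-ol, vinyl group and C3 methyl both syn to the C5=C6 bridge | C=C[C@]1(O)[C@H](C)[C@@]2(C)CC[C@@H]1C=C2
A3 | alternative 2 | 2-[3-(tert-butyldimethylsilyloxy)propyl]-2,3-dimethylcyclohex-3-ene-1-carboxylic acid, acid and propyl chain cis | OC(=O)[C@H]1CCC=C(C)[C@@]1(C)CCCO[Si](C)(C)C(C)(C)C
A4 | alternative 2 | (R)-6-[(E)-6-(tert-butyldimethylsilyloxy)-3-methylhex-2-en-2-yl]oxan-2-one | O=C1CCC[C@@H](O1)/C(C)=C(\C)CCCO[Si](C)(C)C(C)(C)C
A5 | alternative 3 | 7α-acetyl-8α-ethoxy-4β,5β-dimethyl-3α-(tert-butyldimethylsilyloxy)decal-9-ene | CC(=O)[C@@H]1C[C@@]2(C)C(CC[C@@H](O[Si](C)(C)C(C)(C)C)[C@@H]2C)=C[C@@H]1OCC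
A6 | alternative 3 | tert-butyl{[4-((E)-2-ethoxyethenyl)-2,3-dimethylcyclohex-3-en-1-yl]oxy}dimethylsilane, silyloxy and C2 methyl trans (target C3 α, C4 β) | CCO/C=C/C1=C(C)[C@@H](C)[C@H](O[Si](C)(C)C(C)(C)C)CC1
A7 | alternative 3 | but-3-en-2-one | C=CC(C)=O
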